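Ring A of the chromanone bears oxygen at C7 and C8a in a meta relation, hydrogen at C6 and C8, and two neighbouring carbon substituents: the C4 acyl group on C4a and the isopentyl chain on C5. The route cuts C5–C6 and C4a–C8a, which leads back to an acetoacetate-derived bis(silyloxy)diene (C6–C8a) and an alkynone (C4a≡C5). One regioselective [4+2] cycloaddition with aromatisation therefore delivers the crowded resorcinol ketone fully substituted. The alkynone already carries the isopentyl chain, C2 masked as a hydrogenolysable o-xylylene ketal, and the 4-benzyloxy-2-pyrone. A single neutral hydrogenolysis afterwards lets the C8a phenol close ring B. The labile C2 hemiketal is finally fixed as (R) by crystallising its quinidine or quinine salt.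

Key step: step 9

Assumption: C2 epimerises in solution through the open diketone but is fixed in the crystal, and the alkaloid is chosen so that its less soluble salt holds the (R)-hemiketal (to be checked by X-ray analysis of 20).
Atom numbers are those of the chroman-4-one (O1, C2, C3, C4, C4a, C5–C8, C8a); ring A is the benzene ring and ring B the oxygen ring.

Step 1
Reactants: 1 methyl acetoacetate
Product: 2 methyl 3-(trimethylsilyloxy)but-2-enoate
Conditions: Me3SiCl (1.2 equiv), Et3N (1.3 equiv), hexane, rt; filter, distil
Reagents that add atoms: chlorotrimethylsilane, C[Si](C)(C)Cl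
Why: O-silylation of the enolised β-keto ester with a chlorosilane and an amine base is the standard entry to the mono silyl enol ether, whose alkene geometry does not matter later.

Step 2
Reactants: 2 methyl 3-(trimethylsilyloxy)but-2-enoate
Product: 4 1-methoxy-1,3-bis(trimethylsilyloxy)buta-1,3-diene, via lithium dienolate 3 (not isolated)
Conditions: LiN(iPr)2 (1.1 equiv), THF, −78 °C; Me3SiCl (1.2 equiv), −78 °C → rt; hexane, filter under Ar, concentrate, use fresh
Reagents that add atoms: chlorotrimethylsilane, C[Si](C)(C)Cl; lithium diisopropylamide, [Li+].CC(C)[N-]C(C)C (lithium of 3 only)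
Why: Kinetic γ-deprotonation of the vinylogous ester followed by O-silylation of the dienolate is the usual two-stage preparation of 1-alkoxy-1,3-bis(silyloxy)dienes.

Step 3
Reactants: 5 dimethyl 3-oxoglutarate
Product: 6 dimethyl 2,2'-(1,5-dihydro-3H-2,4-benzodioxepine-3,3-diyl)diacetate
Conditions: 1,2-benzenedimethanol (1.2 equiv), HC(OMe)3 (1.5 equiv), TsOH·H2O (5 mol%), PhMe, 40 °C, volatiles drawn off under slight vacuum
Reagents that add atoms: 1,2-benzenedimethanol, OCc1ccccc1CO
Why: Acid-catalysed ketalisation with an orthoester as irreversible water scavenger is standard for β-keto esters, and the o-xylylene ketal is a known carbonyl protecting group preferred here over a dioxolane because it leaves under neutral hydrogenolysis, so the dehydration-prone 2-hydroxychromanone of the endgame never meets aqueous acid.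

Step 4
Reactants: 1 methyl acetoacetate; 6 dimethyl 2,2'-(1,5-dihydro-3H-2,4-benzodioxepine-3,3-diyl)diacetate
Product: 8 methyl 6-[3-(2-methoxy-2-oxoethyl)-1,5-dihydro-3H-2,4-benzodioxepin-3-yl]-3,5-dioxohexanoate, via dilithium dianion 7 (not isolated)
Conditions: 1 (2.1 equiv), LiN(iPr)2 (4.2 equiv), THF, 0 °C; 6 (1.0 equiv), −78 → −20 °C; AcOH, −78 °C
Reagents that add atoms: lithium diisopropylamide, [Li+].CC(C)[N-]C(C)C (lithium of 7 only)
Why: Claisen-type γ-acylation of an acetoacetate dianion by an ester, known also for ketal-protected 3-oxoglutarates, should stop after one ester because the tricarbonyl product at once quenches the second equivalent of 7 by proton transfer, while the low temperature holds back enolisation of 6 and the β-elimination of a ketal oxygen that would follow.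

Step 5
Reactants: 8 methyl 6-[3-(2-methoxy-2-oxoethyl)-1,5-dihydro-3H-2,4-benzodioxepin-3-yl]-3,5-dioxohexanoate
Product: 9 methyl {3-[(4-hydroxy-2-oxo-2H-pyran-6-yl)methyl]-1,5-dihydro-3H-2,4-benzodioxepin-3-yl}acetate
Conditions: DBU (1.2 equiv), PhMe, 60 °C; brief wash with cold 0.5 M HCl
Reagents that add atoms: none
Why: Base-induced lactonisation of a 3,5-dioxo ester, in which the C5 enolate oxygen acylates the activated β-keto ester carbonyl with loss of methanol, is the standard closure to 4-hydroxy-2-pyrones and is pulled to the stable pyronate salt, whereas the isolated methyl ester on the other ketal arm lacks this activation and should stay.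

Step 6
Reactants: 9 methyl {3-[(4-hydroxy-2-oxo-2H-pyran-6-yl)methyl]-1,5-dihydro-3H-2,4-benzodioxepin-3-yl}acetate
Product: 10 methyl {3-[(4-benzyloxy-2-oxo-2H-pyran-6-yl)methyl]-1,5-dihydro-3H-2,4-benzodioxepin-3-yl}acetate
Conditions: BnOH, PPh3, DIAD, THF, 0 °C → rt
Reagents that add atoms: benzyl alcohol, OCc1ccccc1
Why: Mitsunobu etherification suits the acidic enol (pKa about 5), is known to alkylate 4-hydroxy-2-pyrones at O4, and uses no base, so neither C3 alkylation nor ketal opening by β-elimination is expected.

Step 7
Reactants: 10 methyl {3-[(4-benzyloxy-2-oxo-2H-pyran-6-yl)methyl]-1,5-dihydro-3H-2,4-benzodioxepin-3-yl}acetate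
Product: 11 {3-[(4-benzyloxy-2-oxo-2H-pyran-6-yl)methyl]-1,5-dihydro-3H-2,4-benzodioxepin-3-yl}acetic acid
Conditions: Me3SnOH (4 equiv), 1,2-dichloroethane, 70 °C; brief wash with cold 0.5 M HCl
Reagents that add atoms: trimethyltin hydroxide, C[Sn](C)(C)O
Why: Me3SnOH cleaves methyl esters under almost neutral conditions by tin-assisted hydroxide delivery and should spare the push–pull stabilised pyrone lactone, its vinylogous benzyl ester and the ketal, all of which aqueous alkali could attack.

Step 8
Reactants: 11 {3-[(4-benzyloxy-2-oxo-2H-pyran-6-yl)methyl]-1,5-dihydro-3H-2,4-benzodioxepin-3-yl}acetic acid; 12 5-methylhex-1-yne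
Product: 14 1-{3-[(4-benzyloxy-2-oxo-2H-pyran-6-yl)methyl]-1,5-dihydro-3H-2,4-benzodioxepin-3-yl}-7-methyloct-3-yn-2-one, via acid chloride 13 (not isolated)
Conditions: 1-chloro-N,N,2-trimethylprop-1-en-1-amine (1.1 equiv), CH2Cl2, 0 °C → rt; then 12 (1.2 equiv), PdCl2(PPh3)2 (2 mol%), CuI (4 mol%), Et3N (1.1 equiv), THF, rt
Reagents that add atoms: 1-chloro-N,N,2-trimethylprop-1-en-1-amine, CC(C)=C(Cl)N(C)C (chlorine of 13 only)
Why: The α-chloroenamine turns the acid into 13 without releasing HCl, and the acyl Sonogashira coupling (oxidative addition of zerovalent palladium into the C–Cl bond, transmetalation from the copper acetylide, reductive elimination) then gives the alkynone with a single equivalent of amine, which avoids organolithium reagents that would deprotonate the pyronyl CH2 or open the lactone.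

Step 9
Reactants: 14 1-{3-[(4-benzyloxy-2-oxo-2H-pyran-6-yl)methyl]-1,5-dihydro-3H-2,4-benzodioxepin-3-yl}-7-methyloct-3-yn-2-one; 4 1-methoxy-1,3-bis(trimethylsilyloxy)buta-1,3-diene
Product: 17 1-(2,4-dihydroxy-6-isopentylphenyl)-2-{3-[(4-benzyloxy-2-oxo-2H-pyran-6-yl)methyl]-1,5-dihydro-3H-2,4-benzodioxepin-3-yl}ethanone, via cyclohexadiene adduct 15 (not isolated), via bis-silyl ether 16 (not isolated)
Conditions: 4 (3 equiv), PhMe (2 M in 14), Ar, 60–70 °C, no Lewis acid; then THF, 10% aq citric acid, 0 °C → rt
Reagents that add atoms: none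
Why: This is a normal-electron-demand Diels–Alder reaction, concerted but strongly asynchronous, in which the unsubstituted CH2 terminus of 4 (largest HOMO coefficient) bonds to the alkynone β-carbon (C6–C5) ahead of the bond from the ketene acetal carbon to the α-carbon (C8a–C4a), so the six-membered carbocyclic ring A closes in one intermolecular [4+2] event to give 1,4-cyclohexadiene 15. Adduct 15 loses methanol across C8a/C6 to give arene 16, and citric acid strips both aryl silyl ethers; the closest known reactions are the benzannulations of 1-alkoxy-1,3-bis(silyloxy)butadienes with alkynones and alkynoates to resorcinol ketones and resorcylates. No stereocentre survives, since C8a of 15 becomes planar on aromatisation. Regioselectivity rests on the matched polarisation of the two partners, which places the isopentyl group next to C6–H and the acyl group next to the C8a oxygen. Chemoselectivity is needed against the pyrone, which as a donor-substituted lactone is a poor dienophile for an electron-rich diene but could act as a diene towards the tethered triple bond with loss of CO2, so excess 4, high concentration and a bath of at most 70 °C are used to favour the bimolecular reaction. Lewis acids are left out because they would divert 4 into a Michael–aldol [3+3] closure onto the C4 carbonyl and would endanger the ketal.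

Step 10
Reactants: 17 1-(2,4-dihydroxy-6-isopentylphenyl)-2-{3-[(4-benzyloxy-2-oxo-2H-pyran-6-yl)methyl]-1,5-dihydro-3H-2,4-benzodioxepin-3-yl}ethanone
Product: 19 rac-2,7-dihydroxy-2-[(4-hydroxy-2-oxo-2H-pyran-6-yl)methyl]-5-isopentylchroman-4-one, via open-chain triketone 18 (not isolated)
Conditions: H2 (1 atm), 10% Pd/C, EtOAc–THF, rt; stop at full conversion, filter, concentrate below 30 °C
Reagents that add atoms: none
Why: Catalytic hydrogenolysis cleaves the vinylogous benzyl ester and a benzylic C–O bond of the o-xylylene ketal (the documented removal of this group), the hemiketal left behind collapses to the C2 ketone 18, and the C8a hydroxyl adds to it in a 6-exo-trig closure of ring B to give the favoured hemiketal as the racemate, all in a neutral medium that does not drive dehydration to the chromone.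

Step 11
Reactants: 19 rac-2,7-dihydroxy-2-[(4-hydroxy-2-oxo-2H-pyran-6-yl)methyl]-5-isopentylchroman-4-one
Product: 20 quinidinium or quininium 6-{[(2R)-2,7-dihydroxy-5-isopentyl-4-oxochroman-2-yl]methyl}-2-oxo-2H-pyran-4-olate
Conditions: quinidine or quinine (1.05 equiv, the one that gives the drawn C2 configuration in the crystal), MeCN, stirred slurry, temperature cycles between 35 and 20 °C, seeded; filter, wash with cold MeCN
Reagents that add atoms: quinidine or quinine, COC1=CC2=C(C=CN=C2C=C1)C(C3CC4CCN3CC4C=C)O
Why: Proposed new method: the 4-hydroxypyrone (pKa about 5) protonates the quinuclidine nitrogen of the alkaloid to give two diastereomeric salts, C2 epimerises in the liquor by amine-catalysed ring–chain tautomerism through 18, and steady removal of the less soluble (R)-salt into the crystal should drain the whole pool into one diastereomer, so the C2 stereocentre is set by lattice selection under thermodynamic control; the closest known reaction types are the crystallisation-induced diastereomer transformation of configurationally labile carboxylic acids as alkaloid salts and the crystallisation-driven anomerisation of lactols, neither of which has been shown for a 2-hydroxychromanone hemiketal.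

Step 12
Reactants: 20 quinidinium or quininium 6-{[(2R)-2,7-dihydroxy-5-isopentyl-4-oxochroman-2-yl]methyl}-2-oxo-2H-pyran-4-olate
Product: 21 (2R)-2,7-dihydroxy-2-[(4-hydroxy-2-oxo-2H-pyran-6-yl)methyl]-5-isopentylchroman-4-one
Conditions: EtOAc / 0.5 M HCl, 0 °C, fast phase split; Na2SO4, concentrate cold, precipitate with heptane at −20 °C, store as solid
Reagents that add atoms: none
Why: This is plain proton transfer in which the mineral acid protonates the pyronate and carries the alkaloid into the water layer, and at 0 °C, without base and within minutes, ring opening of the hemiketal should be too slow to erode C2, which is then held again in the solid state.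

Compound list
1 | methyl acetoacetate | CC(=O)CC(=O)OC | starting material
2 | methyl 3-(trimethylsilyloxy)but-2-enoate | COC(=O)C=C(C)O[Si](C)(C)C | intermediate
3 | lithium 1-methoxy-3-(trimethylsilyloxy)buta-1,3-dien-1-olate | [Li+].C=C(O[Si](C)(C)C)C=C([O-])OC | intermediate
4 | 1-methoxy-1,3-bis(trimethylsilyloxy)buta-1,3-diene | C=C(O[Si](C)(C)C)C=C(OC)O[Si](C)(C)C | intermediate
5 | dimethyl 3-oxoglutarate | COC(=O)CC(=O)CC(=O)OC | starting material
6 | dimethyl 2,2'-(1,5-dihydro-3H-2,4-benzodioxepine-3,3-diyl)diacetate | COC(=O)CC1(CC(=O)OC)OCc2ccccc2CO1 | intermediate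
7 | dilithium dianion of methyl acetoacetate | [Li+].[Li+].C=C([O-])C=C([O-])OC | intermediate
8 | methyl 6-[3-(2-methoxy-2-oxoethyl)-1,5-dihydro-3H-2,4-benzodioxepin-3-yl]-3,5-dioxohexanoate | COC(=O)CC(=O)CC(=O)CC1(CC(=O)OC)OCc2ccccc2CO1 | intermediate
9 | methyl {3-[(4-hydroxy-2-oxo-2H-pyran-6-yl)methyl]-1,5-dihydro-3H-2,4-benzodioxepin-3-yl}acetate | COC(=O)CC1(Cc2cc(O)cc(=O)o2)OCc2ccccc2CO1 | intermediate
10 | methyl {3-[(4-benzyloxy-2-oxo-2H-pyran-6-yl)methyl]-1,5-dihydro-3H-2,4-benzodioxepin-3-yl}acetate | COC(=O)CC1(Cc2cc(OCc3ccccc3)cc(=O)o2)OCc2ccccc2CO1 | intermediate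
11 | {3-[(4-benzyloxy-2-oxo-2H-pyran-6-yl)methyl]-1,5-dihydro-3H-2,4-benzodioxepin-3-yl}acetic acid | OC(=O)CC1(Cc2cc(OCc3ccccc3)cc(=O)o2)OCc2ccccc2CO1 | intermediate
12 | 5-methylhex-1-yne | CC(C)CCC#C | starting material
13 | {3-[(4-benzyloxy-2-oxo-2H-pyran-6-yl)methyl]-1,5-dihydro-3H-2,4-benzodioxepin-3-yl}acetyl chloride | ClC(=O)CC1(Cc2cc(OCc3ccccc3)cc(=O)o2)OCc2ccccc2CO1 | intermediate
14 | alkynone: 1-{3-[(4-benzyloxy-2-oxo-2H-pyran-6-yl)methyl]-1,5-dihydro-3H-2,4-benzodioxepin-3-yl}-7-methyloct-3-yn-2-one | CC(C)CCC#CC(=O)CC1(Cc2cc(OCc3ccccc3)cc(=O)o2)OCc2ccccc2CO1 | intermediate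
15 | 1,4-cyclohexadiene cycloadduct (C8a bears OMe and OSiMe3, racemic at C8a) | CC(C)CCC1=C(C(=O)CC2(Cc3cc(OCc4ccccc4)cc(=O)o3)OCc3ccccc3CO2)C(OC)(O[Si](C)(C)C)C=C(O[Si](C)(C)C)C1 | intermediate
16 | 2,4-bis(trimethylsilyloxy)-6-isopentylphenyl ketone | CC(C)CCc1cc(O[Si](C)(C)C)cc(O[Si](C)(C)C)c1C(=O)CC1(Cc2cc(OCc3ccccc3)cc(=O)o2)OCc2ccccc2CO1 | intermediate
17 | 2,4-dihydroxy-6-isopentylphenyl ketone with C2 o-xylylene ketal and benzyloxypyrone | CC(C)CCc1cc(O)cc(O)c1C(=O)CC1(Cc2cc(OCc3ccccc3)cc(=O)o2)OCc2ccccc2CO1 | intermediate
18 | 1-(2,4-dihydroxy-6-isopentylphenyl)-4-(4-hydroxy-2-oxo-2H-pyran-6-yl)butane-1,3-dione | CC(C)CCc1cc(O)cc(O)c1C(=O)CC(=O)Cc1cc(O)cc(=O)o1 | intermediate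
19 | rac-2,7-dihydroxy-2-[(4-hydroxy-2-oxo-2H-pyran-6-yl)methyl]-5-isopentylchroman-4-one | CC(C)CCc1cc(O)cc2c1C(=O)CC(O)(Cc1cc(O)cc(=O)o1)O2 | intermediate
20 | quinidinium or quininium salt of the (2R)-hemiketal pyronate (the alkaloid is drawn without stereodescriptors throughout) | CC(C)CCc1cc(O)cc2c1C(=O)C[C@@](O)(Cc1cc([O-])cc(=O)o1)O2.COC1=CC2=C(C=CN=C2C=C1)C(C3CC4CC[NH+]3CC4C=C)O | intermediate
21 | (2R)-2,7-dihydroxy-2-[(4-hydroxy-2-oxo-2H-pyran-6-yl)methyl]-5-isopentylchroman-4-one | CC(C)CCc1cc(O)cc2c1C(=O)C[C@@](O)(Cc1cc(O)cc(=O)o1)O2 | target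

Total step count: 12. Longest linear sequence: 10 steps (steps 3–12, from dimethyl 3-oxoglutarate 5).

Steps most likely to fail

Step 11.
- **What may go wrong:** The two diastereomeric salts may crystallise together or separate as an oil. Ring–chain exchange may be too slow to feed the crystal. The amine may also promote slow dehydration towards the chromone.
- **Fallback:** It sets out from 19 and comes back at 21. The racemate is resolved by preparative enantioselective chromatography on an immobilised polysaccharide carbamate phase at about 5 °C with a neutral eluent, a known way of separating stereolabile hemiketals. The unwanted (2S)-hemiketal F1 is re-equilibrated to 19 by warming with a trace of Et3N and fed back.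

Step 9.
- **What may go wrong:** The cycloaddition may be too slow at the temperature the substrate tolerates. The pyrone could then add as a diene across the tethered triple bond with extrusion of CO2, or diene 4 could be lost by protodesilylation before it reacts.
- **Fallback:** It sets out from 6 and comes back at 19, and it forms ring A before any pyrone is present.
  - Diester 6 is treated with MeNH(OMe)·HCl (1 equiv) and iPrMgCl (2 equiv) in THF at −20 °C to give the mono N-methoxy-N-methylamide ester F2.
  - The lithium acetylide of 12 (n-BuLi, THF, −78 °C) adds to the amide to give the alkynone ester F3.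
  - F3 and 4 undergo the same benzannulation, now free to be heated to 110 °C, to give the resorcinol ketone ester F4.
  - An excess of dianion 7 (at least 4 equiv, the first two spent on the phenols, whose phenoxides also shield the aryl ketone) acylates at the ester to give the dioxo ester F5.
  - DBU closes the hydroxypyrone F6.
  - Hydrogenolysis as in step 10 removes the ketal and gives 19.

Step 4.
- **What may go wrong:** Acylation may occur at both esters. Proton transfer from 6 to the dianion may be followed by β-elimination of a ketal oxygen. The product polyanion may close onto the remaining ester.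
- **Fallback:** It sets out from 6 and comes back at 8 without any strong base.
  - KOH (1.0 equiv) in MeOH–THF at 0 °C gives the half ester F7.
  - 1-Chloro-N,N,2-trimethylprop-1-en-1-amine gives its acid chloride F8.
  - Diene 4 (1.5 equiv, CH2Cl2, −78 → 20 °C, then aqueous work-up) is acylated at its CH2 terminus, the known neutral counterpart of the dianion acylation, to give 8.

Further compounds
F1 | step 11 | (2S)-2,7-dihydroxy-2-[(4-hydroxy-2-oxo-2H-pyran-6-yl)methyl]-5-isopentylchroman-4-one | CC(C)CCc1cc(O)cc2c1C(=O)C[C@](O)(Cc1cc(O)cc(=O)o1)O2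
F2 | step 9 | methyl (3-{2-[methoxy(methyl)amino]-2-oxoethyl}-1,5-dihydro-3H-2,4-benzodioxepin-3-yl)acetate | COC(=O)CC1(CC(=O)N(C)OC)OCc2ccccc2CO1
F3 | step 9 | methyl [3-(7-methyl-2-oxooct-3-yn-1-yl)-1,5-dihydro-3H-2,4-benzodioxepin-3-yl]acetate | CC(C)CCC#CC(=O)CC1(CC(=O)OC)OCc2ccccc2CO1
F4 | step 9 | methyl {3-[2-(2,4-dihydroxy-6-isopentylphenyl)-2-oxoethyl]-1,5-dihydro-3H-2,4-benzodioxepin-3-yl}acetate | CC(C)CCc1cc(O)cc(O)c1C(=O)CC1(CC(=O)OC)OCc2ccccc2CO1
F5 | step 9 | methyl 6-{3-[2-(2,4-dihydroxy-6-isopentylphenyl)-2-oxoethyl]-1,5-dihydro-3H-2,4-benzodioxepin-3-yl}-3,5-dioxohexanoate | CC(C)CCc1cc(O)cc(O)c1C(=O)CC1(CC(=O)CC(=O)CC(=O)OC)OCc2ccccc2CO1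
F6 | step 9 | 1-(2,4-dihydroxy-6-isopentylphenyl)-2-{3-[(4-hydroxy-2-oxo-2H-pyran-6-yl)methyl]-1,5-dihydro-3H-2,4-benzodioxepin-3-yl}ethanone | CC(C)CCc1cc(O)cc(O)c1C(=O)CC1(Cc2cc(O)cc(=O)o2)OCc2ccccc2CO1
F7 | step 4 | [3-(2-methoxy-2-oxoethyl)-1,5-dihydro-3H-2,4-benzodioxepin-3-yl]acetic acid | OC(=O)CC1(CC(=O)OC)OCc2ccccc2CO1
F8 | step 4 | methyl [3-(2-chloro-2-oxoethyl)-1,5-dihydro-3H-2,4-benzodioxepin-3-yl]acetate | ClC(=O)CC1(CC(=O)OC)OCc2ccccc2CO1
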